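**Retrosynthetic overview**

1. Numbering used throughout (halimane): ring A = C1–C5 and C10, with the C3 ketone and quaternary C4 (C18 methyl, C19 acetoxymethyl); ring B = C5–C10, with the C6 ketone, C7 enol, C8 (C17 methyl) and quaternary C9 (C20 methyl, C11–C16 chain).
2. Last disconnection: the C6–C7 bond of the ring B diosphenol, leading to keto aldehyde 24 in which C6 is held as a butenolide on the C19 oxygen. A carbene-generated acyl anion at C7 is acylated by this lactone; this closes ring B, gives the C6/C7 dione (diosphenol) level directly and frees the C19 hydroxyl. The feature that allows it: C6 and C7 are the two carbons of a 1,2-dione that can enolise only toward C8 (C5 is sp2), C6 and C9 are held cis on the C5=C10 double bond, and O19 lies 1,4 to C6 so it can carry C6 as a five-membered lactone.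
3. C9: enantioselective Ireland–Claisen rearrangement of propanoate 12, which also brings C7, C8 and C17; the vinyl group left behind becomes the side chain by B-alkyl Suzuki coupling with iodide 20.
4. C6 and the lactone come from carbonylative lactonisation of dienyl triflate 10; the C9–C10 bond from Michael addition of the ring A enolate to ethyl but-2-ynoate; C4 from desymmetrising transfer hydrogenation of dione 2.
5. Ring order: ring A (from 1), then the temporary lactone ring (step 7), then ring B (step 16), followed by acetylation and desilylation.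

Key step: step 16

Remark 1: the sense of induction of the ruthenium catalyst (step 2) and of the chiral boron controller (step 9) is assigned by analogy with related substrates; if either proves opposite, its mirror-image form is used.
Remark 2: C8 is carried as a mixture of epimers from step 9 to step 15 and is written without a stereodescriptor, because it becomes sp2 in step 16; the C3 carbinol configuration (steps 2–13) is likewise inconsequential because C3 is reoxidised.

**Route**

Step 1
Reactants: 1 2-methylcyclohexane-1,3-dione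
Product: 2 2-(hydroxymethyl)-2-methylcyclohexane-1,3-dione
Conditions: 37% aq. HCHO, Et3N (cat.), THF/H2O, 0 °C to rt
Reagents that add atoms: formaldehyde, C=O
Why: Aldol hydroxymethylation of the acidic C2 position of a 2-alkyl-1,3-dione with formaldehyde should give the quaternary, still achiral hydroxymethyl dione.

Step 2
Reactants: 2 2-(hydroxymethyl)-2-methylcyclohexane-1,3-dione
Product: 3 (2S,3S)-3-hydroxy-2-(hydroxymethyl)-2-methylcyclohexan-1-one
Conditions: RuCl(p-cymene)[(S,S)-TsDPEN] (1 mol %), HCO2H/Et3N (5:2), CH2Cl2, rt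
Reagents that add atoms: none
Why: Asymmetric transfer hydrogenation desymmetrises the 2,2-disubstituted 1,3-dione by reducing one of the two enantiotopic carbonyl groups, which sets the quaternary centre C4 under catalyst control together with the C3 carbinol, and the hydroxy ketone should be reduced further only slowly.

Step 3
Reactants: 3 (2S,3S)-3-hydroxy-2-(hydroxymethyl)-2-methylcyclohexan-1-one
Product: 4 (2S,3S)-2-methyl-3-[(triethylsilyl)oxy]-2-{[(triethylsilyl)oxy]methyl}cyclohexan-1-one
Conditions: TESOTf (2.5 equiv), 2,6-lutidine, CH2Cl2, −78 to 0 °C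
Reagents that add atoms: triethylsilyl trifluoromethanesulfonate, CC[Si](CC)(CC)OS(=O)(=O)C(F)(F)F
Why: Silylation with the silyl triflate should proceed even at the hindered secondary alcohol and blocks retro-aldol loss of formaldehyde in the basic steps that follow.

Step 4
Reactants: 4 (2S,3S)-2-methyl-3-[(triethylsilyl)oxy]-2-{[(triethylsilyl)oxy]methyl}cyclohexan-1-one; 5 ethyl but-2-ynoate
Product: 8 ethyl (2E)-3-[(3S,4S)-3-methyl-4-[(triethylsilyl)oxy]-3-{[(triethylsilyl)oxy]methyl}-2-{[(trifluoromethyl)sulfonyl]oxy}cyclohex-1-en-1-yl]but-2-enoate, via lithium enolate 6 (not isolated), via lithium dienolate 7 (not isolated)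
Conditions: LDA, THF, −78 °C; 5, −78 to 0 °C; then PhNTf2, 0 °C to rt
Reagents that add atoms: N-phenylbis(trifluoromethanesulfonimide), O=S(=O)(N(c1ccccc1)S(=O)(=O)C(F)(F)F)C(F)(F)F
Why: The ketone can enolise only toward C10 because C4 is quaternary, Michael addition of this lithium enolate to the alkynoate followed by proton transfer should give the extended dienolate, and O-sulfonylation of its ketone oxygen fixes the tetrasubstituted C5=C10 enol triflate with the thermodynamically preferred E enoate (ring trans to ester).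

Step 5
Reactants: 8 ethyl (2E)-3-[(3S,4S)-3-methyl-4-[(triethylsilyl)oxy]-3-{[(triethylsilyl)oxy]methyl}-2-{[(trifluoromethyl)sulfonyl]oxy}cyclohex-1-en-1-yl]but-2-enoate
Product: 9 (5S,6S)-2-[(2E)-4-hydroxybut-2-en-2-yl]-6-methyl-5-[(triethylsilyl)oxy]-6-{[(triethylsilyl)oxy]methyl}cyclohex-1-en-1-yl trifluoromethanesulfonate
Conditions: DIBAL-H (2.2 equiv), CH2Cl2, −78 °C; Rochelle salt work-up
Reagents that add atoms: none
Why: 1,2-Reduction of the conjugated ester by DIBAL-H should give the allylic alcohol without touching the enol triflate or the silyl ethers.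

Step 6
Reactants: 9 (5S,6S)-2-[(2E)-4-hydroxybut-2-en-2-yl]-6-methyl-5-[(triethylsilyl)oxy]-6-{[(triethylsilyl)oxy]methyl}cyclohex-1-en-1-yl trifluoromethanesulfonate
Product: 10 (5S,6S)-6-(hydroxymethyl)-2-[(2E)-4-hydroxybut-2-en-2-yl]-6-methyl-5-[(triethylsilyl)oxy]cyclohex-1-en-1-yl trifluoromethanesulfonate
Conditions: PPTS (0.1 equiv), MeOH/CH2Cl2 (1:4), 0 °C
Reagents that add atoms: none
Why: Acid-catalysed methanolysis removes a primary triethylsilyl ether much faster than a secondary one flanked by a quaternary carbon, so the C19 hydroxyl should be freed selectively.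

Step 7
Reactants: 10 (5S,6S)-6-(hydroxymethyl)-2-[(2E)-4-hydroxybut-2-en-2-yl]-6-methyl-5-[(triethylsilyl)oxy]cyclohex-1-en-1-yl trifluoromethanesulfonate
Product: 11 (3aS,4S)-7-[(2E)-4-hydroxybut-2-en-2-yl]-3a-methyl-4-[(triethylsilyl)oxy]-3a,4,5,6-tetrahydro-2-benzofuran-1(3H)-one
Conditions: Pd(OAc)2 (5 mol %), dppp (6 mol %), CO (1 atm), Et3N, DMF, 60 °C
Reagents that add atoms: carbon monoxide, [C-]#[O+]
Why: Palladium-catalysed carbonylation of the enol triflate with capture of the acylpalladium species by the neighbouring C19 hydroxyl (carbonylative lactonisation) should install C6 as a five-membered butenolide, while the remote allylic hydroxyl on the E double bond cannot reach the acyl group.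

Step 8
Reactants: 11 (3aS,4S)-7-[(2E)-4-hydroxybut-2-en-2-yl]-3a-methyl-4-[(triethylsilyl)oxy]-3a,4,5,6-tetrahydro-2-benzofuran-1(3H)-one
Product: 12 (2E)-3-[(3aS,4S)-3a-methyl-1-oxo-4-[(triethylsilyl)oxy]-1,3,3a,4,5,6-hexahydro-2-benzofuran-7-yl]but-2-en-1-yl propanoate
Conditions: EtCOCl, pyridine, DMAP (cat.), CH2Cl2, 0 °C
Reagents that add atoms: propanoyl chloride, CCC(=O)Cl
Why: Standard acylation of the only free hydroxyl (primary, allylic) should give the propanoate needed for the ester enolate Claisen rearrangement.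

Step 9
Reactants: 12 (2E)-3-[(3aS,4S)-3a-methyl-1-oxo-4-[(triethylsilyl)oxy]-1,3,3a,4,5,6-hexahydro-2-benzofuran-7-yl]but-2-en-1-yl propanoate
Product: 14 (3R)-2,3-dimethyl-3-[(3aS,4S)-3a-methyl-1-oxo-4-[(triethylsilyl)oxy]-1,3,3a,4,5,6-hexahydro-2-benzofuran-7-yl]pent-4-enoic acid (C2 epimers), via boron enolate 13 (not isolated)
Conditions: (4S,5S)-2-bromo-4,5-diphenyl-1,3-bis{[3,5-bis(trifluoromethyl)phenyl]sulfonyl}-1,3,2-diazaborolidine (1.2 equiv), Et3N, toluene/hexane, −78 °C to rt; aqueous work-up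
Reagents that add atoms: none
Why: In this enantioselective boron-enolate Ireland–Claisen rearrangement the chiral boron ketene acetal rearranges through a chair transition state, the sulfonamide-substituted boron fixes which enolate face bonds to C9 and the E geometry of the allyl unit translates this into the configuration of the new quaternary centre C9, while C8, C17 and C7 arrive in the same step and the soft enolisation leaves the butenolide untouched.

Step 10
Reactants: 14 (3R)-2,3-dimethyl-3-[(3aS,4S)-3a-methyl-1-oxo-4-[(triethylsilyl)oxy]-1,3,3a,4,5,6-hexahydro-2-benzofuran-7-yl]pent-4-enoic acid (C2 epimers)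
Product: 16 (3aS,4S)-7-[(3R)-5-hydroxy-3,4-dimethylpent-1-en-3-yl]-3a-methyl-4-[(triethylsilyl)oxy]-3a,4,5,6-tetrahydro-2-benzofuran-1(3H)-one, via mixed carbonic anhydride 15 (not isolated)
Conditions: i-BuOCOCl, N-methylmorpholine, THF, −15 °C; then NaBH4, H2O/MeOH, 0 °C
Reagents that add atoms: none
Why: Borohydride reduction of the acid through its mixed carbonic anhydride is selective for the activated acyl group and should leave the hindered tetrasubstituted butenolide and the vinyl group untouched.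

Step 11
Reactants: 17 but-2-yn-1-ol
Product: 18 (but-2-yn-1-yloxy)(tert-butyl)diphenylsilane
Conditions: TBDPSCl, imidazole, CH2Cl2, rt
Reagents that add atoms: tert-butyl(chloro)diphenylsilane, CC(C)(C)[Si](Cl)(c1ccccc1)c1ccccc1
Why: Routine silylation of a primary alcohol gives an ether that survives the later acidic, basic and oxidative steps until the last step.

Step 12
Reactants: 18 (but-2-yn-1-yloxy)(tert-butyl)diphenylsilane
Product: 20 tert-butyl{[(2E)-3-iodobut-2-en-1-yl]oxy}diphenylsilane, via alkenylzirconocene 19 (not isolated)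
Conditions: Cp2Zr(H)Cl (2 equiv), THF, rt to 50 °C; then I2, 0 °C
Reagents that add atoms: iodine, II
Why: syn-Hydrozirconation with excess Cp2Zr(H)Cl equilibrates zirconium to the less hindered methyl-bearing alkyne carbon, and iodinolysis with retention should give the E alkenyl iodide.

Step 13
Reactants: 16 (3aS,4S)-7-[(3R)-5-hydroxy-3,4-dimethylpent-1-en-3-yl]-3a-methyl-4-[(triethylsilyl)oxy]-3a,4,5,6-tetrahydro-2-benzofuran-1(3H)-one; 20 tert-butyl{[(2E)-3-iodobut-2-en-1-yl]oxy}diphenylsilane
Product: 22 (3aS,4S)-7-[(3R,6E)-8-{[tert-butyl(diphenyl)silyl]oxy}-1-hydroxy-2,3,6-trimethyloct-6-en-3-yl]-3a-methyl-4-[(triethylsilyl)oxy]-3a,4,5,6-tetrahydro-2-benzofuran-1(3H)-one, via B-alkyl-9-BBN 21 (not isolated)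
Conditions: 9-BBN dimer (2.2 equiv B–H), THF, rt; then 20, PdCl2(dppf) (5 mol %), AsPh3, 3 M aq. K3PO4, DMF, rt
Reagents that add atoms: none
Why: Anti-Markovnikov hydroboration of the only unhindered alkene (the vinyl group) followed by B-alkyl Suzuki–Miyaura coupling with the alkenyl iodide, which proceeds with retention of the E geometry, should attach the side chain.

Step 14
Reactants: 22 (3aS,4S)-7-[(3R,6E)-8-{[tert-butyl(diphenyl)silyl]oxy}-1-hydroxy-2,3,6-trimethyloct-6-en-3-yl]-3a-methyl-4-[(triethylsilyl)oxy]-3a,4,5,6-tetrahydro-2-benzofuran-1(3H)-one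
Product: 23 (3aS,4S)-7-[(3R,6E)-8-{[tert-butyl(diphenyl)silyl]oxy}-1-hydroxy-2,3,6-trimethyloct-6-en-3-yl]-4-hydroxy-3a-methyl-3a,4,5,6-tetrahydro-2-benzofuran-1(3H)-one
Conditions: HF·pyridine, pyridine, THF, 0 °C
Reagents that add atoms: none
Why: Buffered fluoride cleaves the triethylsilyl ether far faster than the tert-butyldiphenylsilyl ether.

Step 15
Reactants: 23 (3aS,4S)-7-[(3R,6E)-8-{[tert-butyl(diphenyl)silyl]oxy}-1-hydroxy-2,3,6-trimethyloct-6-en-3-yl]-4-hydroxy-3a-methyl-3a,4,5,6-tetrahydro-2-benzofuran-1(3H)-one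
Product: 24 (3aS)-7-[(3R,6E)-8-{[tert-butyl(diphenyl)silyl]oxy}-2,3,6-trimethyl-1-oxooct-6-en-3-yl]-3a-methyl-5,6-dihydro-2-benzofuran-1,4(3H,3aH)-dione
Conditions: DMP (3 equiv), NaHCO3, CH2Cl2, rt
Reagents that add atoms: none
Why: Periodinane oxidation should convert the secondary alcohol into the C3 ketone and the primary alcohol into the C7 aldehyde in one operation under neutral conditions that the lactone tolerates.

Step 16
Reactants: 24 (3aS)-7-[(3R,6E)-8-{[tert-butyl(diphenyl)silyl]oxy}-2,3,6-trimethyl-1-oxooct-6-en-3-yl]-3a-methyl-5,6-dihydro-2-benzofuran-1,4(3H,3aH)-dione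
Product: 25 (1S,5S)-5-[(3E)-5-{[tert-butyl(diphenyl)silyl]oxy}-3-methylpent-3-en-1-yl]-7-hydroxy-1-(hydroxymethyl)-1,5,6-trimethyl-3,4-dihydronaphthalene-2,8(1H,5H)-dione (in equilibrium with its 6,19-hemiketal)
Conditions: 2-(pentafluorophenyl)-6,7-dihydro-5H-pyrrolo[2,1-c][1,2,4]triazol-2-ium tetrafluoroborate (20 mol %), i-Pr2NEt (1.5 equiv), THF (0.02 M), 40 °C
Reagents that add atoms: none
Why: Proposed new method: the carbene adds to the only aldehyde (C7) to give an acyl anion equivalent (Breslow intermediate) that attacks the butenolide carbonyl C6, the tetrahedral adduct loses the carbene to give the 6,19-hemiketal of the C6,C7-dione, and ring opening followed by enolisation toward C8 (the only side bearing a hydrogen) gives the diosphenol, whose deprotonation by the amine drains the equilibria in the way enolate formation drives a Claisen condensation. The closest known reaction types are the carbene-catalysed intramolecular crossed benzoin of keto aldehydes and the Stetter reaction, here with a conjugated five-membered lactone, more electrophilic than an open-chain ester, as the acceptor. Ring B is closed in a 6-exo-trig mode at a carbonyl carbon that the cis C5=C10 double bond and the quaternary C9 hold next to the aldehyde. No new stereocentre is formed and the C8 epimers converge because C8 becomes sp2. The step needs selectivity of the acyl anion for C6 over the C3 ketone and the conjugate position C10: attack at C3 would give a bridged seven-membered ring and attack at C10 a four-membered ring, and C10 is fully substituted, so only the six-membered closure is geometrically open. The main competitor, aldol reaction between the C3 ketone enolate and the aldehyde, is held back by the weak amine base and high dilution.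

Step 17
Reactants: 25 (1S,5S)-5-[(3E)-5-{[tert-butyl(diphenyl)silyl]oxy}-3-methylpent-3-en-1-yl]-7-hydroxy-1-(hydroxymethyl)-1,5,6-trimethyl-3,4-dihydronaphthalene-2,8(1H,5H)-dione
Product: 27 [(1S,5S)-5-[(3E)-5-{[tert-butyl(diphenyl)silyl]oxy}-3-methylpent-3-en-1-yl]-7-hydroxy-1,5,6-trimethyl-2,8-dioxo-1,2,3,4,5,8-hexahydronaphthalen-1-yl]methyl acetate, via diacetate 26 (not isolated)
Conditions: Ac2O, pyridine, DMAP (cat.), CH2Cl2, rt; then NaHCO3, MeOH, 0 °C
Reagents that add atoms: acetic anhydride, CC(=O)OC(C)=O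
Why: Acetylation traps the open hydroxy ketone form as the C19 acetate and also esterifies the diosphenol, and the enol acetate of the acidic diosphenol should then be methanolysed under conditions that leave the hindered primary alkyl acetate intact.

Step 18
Reactants: 27 [(1S,5S)-5-[(3E)-5-{[tert-butyl(diphenyl)silyl]oxy}-3-methylpent-3-en-1-yl]-7-hydroxy-1,5,6-trimethyl-2,8-dioxo-1,2,3,4,5,8-hexahydronaphthalen-1-yl]methyl acetate
Product: 28 [(1S,5S)-7-hydroxy-5-[(3E)-5-hydroxy-3-methylpent-3-en-1-yl]-1,5,6-trimethyl-2,8-dioxo-1,2,3,4,5,8-hexahydronaphthalen-1-yl]methyl acetate (CNP0512382.1)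
Conditions: HF·pyridine, THF, 0 °C to rt
Reagents that add atoms: none
Why: Fluoride-mediated desilylation under mildly acidic conditions should free the allylic alcohol without cleaving or migrating the acetate.

**Compound list**

1 | 2-methylcyclohexane-1,3-dione | CC1C(=O)CCCC1=O | starting material
2 | 2-(hydroxymethyl)-2-methylcyclohexane-1,3-dione | CC1(CO)C(=O)CCCC1=O | intermediate
3 | (2S,3S)-3-hydroxy-2-(hydroxymethyl)-2-methylcyclohexan-1-one | OC[C@@]1(C)[C@@H](O)CCCC1=O | intermediate
4 | (2S,3S)-2-methyl-3-[(triethylsilyl)oxy]-2-{[(triethylsilyl)oxy]methyl}cyclohexan-1-one | CC[Si](CC)(CC)OC[C@@]1(C)[C@@H](O[Si](CC)(CC)CC)CCCC1=O | intermediate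
5 | ethyl but-2-ynoate | CC#CC(=O)OCC | starting material
6 | lithium enolate of 4 (enolised toward C10) | CC[Si](CC)(CC)OC[C@@]1(C)[C@@H](O[Si](CC)(CC)CC)CCC=C1O[Li] | intermediate
7 | lithium dienolate, Michael adduct of 6 and 5 | CC[Si](CC)(CC)OC[C@@]1(C)[C@@H](O[Si](CC)(CC)CC)CCC(/C(C)=C/C(=O)OCC)=C1O[Li] | intermediate
8 | ethyl (2E)-3-[(3S,4S)-3-methyl-4-[(triethylsilyl)oxy]-3-{[(triethylsilyl)oxy]methyl}-2-{[(trifluoromethyl)sulfonyl]oxy}cyclohex-1-en-1-yl]but-2-enoate | CC[Si](CC)(CC)OC[C@@]1(C)[C@@H](O[Si](CC)(CC)CC)CCC(/C(C)=C/C(=O)OCC)=C1OS(=O)(=O)C(F)(F)F | intermediate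
9 | (5S,6S)-2-[(2E)-4-hydroxybut-2-en-2-yl]-6-methyl-5-[(triethylsilyl)oxy]-6-{[(triethylsilyl)oxy]methyl}cyclohex-1-en-1-yl trifluoromethanesulfonate | CC[Si](CC)(CC)OC[C@@]1(C)[C@@H](O[Si](CC)(CC)CC)CCC(/C(C)=C/CO)=C1OS(=O)(=O)C(F)(F)F | intermediate
10 | (5S,6S)-6-(hydroxymethyl)-2-[(2E)-4-hydroxybut-2-en-2-yl]-6-methyl-5-[(triethylsilyl)oxy]cyclohex-1-en-1-yl trifluoromethanesulfonate | OC[C@@]1(C)[C@@H](O[Si](CC)(CC)CC)CCC(/C(C)=C/CO)=C1OS(=O)(=O)C(F)(F)F | intermediate
11 | (3aS,4S)-7-[(2E)-4-hydroxybut-2-en-2-yl]-3a-methyl-4-[(triethylsilyl)oxy]-3a,4,5,6-tetrahydro-2-benzofuran-1(3H)-one | O=C1OC[C@@]2(C)[C@@H](O[Si](CC)(CC)CC)CCC(/C(C)=C/CO)=C12 | intermediate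
12 | (2E)-3-[(3aS,4S)-3a-methyl-1-oxo-4-[(triethylsilyl)oxy]-1,3,3a,4,5,6-hexahydro-2-benzofuran-7-yl]but-2-en-1-yl propanoate | O=C1OC[C@@]2(C)[C@@H](O[Si](CC)(CC)CC)CCC(/C(C)=C/COC(=O)CC)=C12 | intermediate
13 | boron ketene acetal of 12 carrying the (4S,5S)-4,5-diphenyl-1,3-bis(arylsulfonyl)-1,3,2-diazaborolidin-2-yl group on the enolate oxygen (enolate geometry left open; it affects only C8) | O=C1OC[C@@]2(C)[C@@H](O[Si](CC)(CC)CC)CCC(/C(C)=C/COC(=CC)OB3N(S(=O)(=O)c4cc(C(F)(F)F)cc(C(F)(F)F)c4)[C@@H](c4ccccc4)[C@H](c4ccccc4)N3S(=O)(=O)c3cc(C(F)(F)F)cc(C(F)(F)F)c3)=C12 | intermediate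
14 | (3R)-2,3-dimethyl-3-[(3aS,4S)-3a-methyl-1-oxo-4-[(triethylsilyl)oxy]-1,3,3a,4,5,6-hexahydro-2-benzofuran-7-yl]pent-4-enoic acid (C2 epimers) | O=C1OC[C@@]2(C)[C@@H](O[Si](CC)(CC)CC)CCC([C@](C(C)C(=O)O)(C)C=C)=C12 | intermediate
15 | mixed anhydride of 14 with isobutyl hydrogen carbonate | O=C1OC[C@@]2(C)[C@@H](O[Si](CC)(CC)CC)CCC([C@](C(C)C(=O)OC(=O)OCC(C)C)(C)C=C)=C12 | intermediate
16 | (3aS,4S)-7-[(3R)-5-hydroxy-3,4-dimethylpent-1-en-3-yl]-3a-methyl-4-[(triethylsilyl)oxy]-3a,4,5,6-tetrahydro-2-benzofuran-1(3H)-one | O=C1OC[C@@]2(C)[C@@H](O[Si](CC)(CC)CC)CCC([C@](C(C)CO)(C)C=C)=C12 | intermediate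
17 | but-2-yn-1-ol | CC#CCO | starting material
18 | (but-2-yn-1-yloxy)(tert-butyl)diphenylsilane | CC#CCO[Si](c1ccccc1)(c1ccccc1)C(C)(C)C | intermediate
19 | (E)-alkenylzirconocene chloride from 18 (zirconium on the methyl-bearing carbon, trans to the CH2O group) | Cl[Zr](C1C=CC=C1)(C1C=CC=C1)/C(C)=C/CO[Si](c1ccccc1)(c1ccccc1)C(C)(C)C | intermediate
20 | tert-butyl{[(2E)-3-iodobut-2-en-1-yl]oxy}diphenylsilane | I/C(C)=C/CO[Si](c1ccccc1)(c1ccccc1)C(C)(C)C | intermediate
21 | B-alkyl-9-BBN from 16 (boron on the terminal carbon of the former vinyl group; hydroxyl as its 9-BBN borinate) | O=C1OC[C@@]2(C)[C@@H](O[Si](CC)(CC)CC)CCC([C@](C(C)COB3C4CCCC3CCC4)(C)CCB3C4CCCC3CCC4)=C12 | intermediate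
22 | (3aS,4S)-7-[(3R,6E)-8-{[tert-butyl(diphenyl)silyl]oxy}-1-hydroxy-2,3,6-trimethyloct-6-en-3-yl]-3a-methyl-4-[(triethylsilyl)oxy]-3a,4,5,6-tetrahydro-2-benzofuran-1(3H)-one | O=C1OC[C@@]2(C)[C@@H](O[Si](CC)(CC)CC)CCC([C@](C(C)CO)(C)CC/C(C)=C/CO[Si](c3ccccc3)(c3ccccc3)C(C)(C)C)=C12 | intermediate
23 | (3aS,4S)-7-[(3R,6E)-8-{[tert-butyl(diphenyl)silyl]oxy}-1-hydroxy-2,3,6-trimethyloct-6-en-3-yl]-4-hydroxy-3a-methyl-3a,4,5,6-tetrahydro-2-benzofuran-1(3H)-one | O=C1OC[C@@]2(C)[C@@H](O)CCC([C@](C(C)CO)(C)CC/C(C)=C/CO[Si](c3ccccc3)(c3ccccc3)C(C)(C)C)=C12 | intermediate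
24 | (3aS)-7-[(3R,6E)-8-{[tert-butyl(diphenyl)silyl]oxy}-2,3,6-trimethyl-1-oxooct-6-en-3-yl]-3a-methyl-5,6-dihydro-2-benzofuran-1,4(3H,3aH)-dione | O=C1OC[C@@]2(C)C(=O)CCC([C@](C(C)C=O)(C)CC/C(C)=C/CO[Si](c3ccccc3)(c3ccccc3)C(C)(C)C)=C12 | intermediate
25 | (1S,5S)-5-[(3E)-5-{[tert-butyl(diphenyl)silyl]oxy}-3-methylpent-3-en-1-yl]-7-hydroxy-1-(hydroxymethyl)-1,5,6-trimethyl-3,4-dihydronaphthalene-2,8(1H,5H)-dione | OC[C@@]1(C)C(=O)CCC2=C1C(=O)C(O)=C(C)[C@@]2(C)CC/C(C)=C/CO[Si](c3ccccc3)(c3ccccc3)C(C)(C)C | intermediate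
26 | diacetate of 25 (C19 acetate and C7 enol acetate) | CC(=O)OC[C@@]1(C)C(=O)CCC2=C1C(=O)C(OC(C)=O)=C(C)[C@@]2(C)CC/C(C)=C/CO[Si](c3ccccc3)(c3ccccc3)C(C)(C)C | intermediate
27 | [(1S,5S)-5-[(3E)-5-{[tert-butyl(diphenyl)silyl]oxy}-3-methylpent-3-en-1-yl]-7-hydroxy-1,5,6-trimethyl-2,8-dioxo-1,2,3,4,5,8-hexahydronaphthalen-1-yl]methyl acetate | CC(=O)OC[C@@]1(C)C(=O)CCC2=C1C(=O)C(O)=C(C)[C@@]2(C)CC/C(C)=C/CO[Si](c3ccccc3)(c3ccccc3)C(C)(C)C | intermediate
28 | [(1S,5S)-7-hydroxy-5-[(3E)-5-hydroxy-3-methylpent-3-en-1-yl]-1,5,6-trimethyl-2,8-dioxo-1,2,3,4,5,8-hexahydronaphthalen-1-yl]methyl acetate | CC(=O)OC[C@@]1(C)C(=O)CCC2=C1C(=O)C(O)=C(C)[C@@]2(C)CC/C(C)=C/CO | target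

**Step count and risks**

Total step count: 18. Longest linear sequence: 16 steps (steps 1–10 and 13–18); steps 11–12 make the side-chain iodide 20.

Steps most likely to fail:

1. Step 16 (proposed new method). The acyl anion equivalent may add reversibly to the lactone carbonyl without the adduct moving on to the dione, or amine-mediated aldol reaction between the C3 ketone enolate and the aldehyde may outrun the carbene pathway. The fallback sets out from 22 and uses an ordinary aldehyde–aldehyde crossed benzoin. DIBAL-H at −78 °C would reduce the butenolide of 22 to lactol F1. PPTS in methanol would turn it into the cyclic methyl acetal and remove the triethylsilyl group, giving diol acetal F2. Periodinane oxidation would give keto aldehyde acetal F3, and aqueous acetic acid in THF would hydrolyse the acetal to keto aldehyde lactol F4. A thiazolium-derived carbene with Et3N should then effect the intramolecular crossed benzoin between the C7 aldehyde and the C6 aldehyde released by ring opening of the lactol, giving α-ketol F5 with a free C19 hydroxyl. Acetyl chloride and 2,4,6-collidine at −78 °C would acetylate the primary hydroxyl selectively to give ketol acetate F6. Periodinane oxidation of the ketol and enolisation would return to the route at 27.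

2. Step 9. The congested quaternary centre may form with poor facial discrimination by the boron controller, the rearrangement may be too slow, or the Lewis-acidic boron bromide may cleave the silyl ether. The fallback sets out from 11 and replaces the sigmatropic step by a copper-catalysed enantioselective allylic substitution. Diethyl chlorophosphate and DMAP would convert 11 into allylic phosphate F7. CuCl with a chiral sulfonate-bearing imidazolinium salt, NaOMe and isopropenylboronic acid pinacol ester should effect SN2′ substitution, giving bis-alkenyl lactone F8 with the C9 quaternary centre, a vinyl group and an isopropenyl group. 9-BBN would hydroborate the vinyl group selectively, and coupling with 20 under PdCl2(dppf) catalysis would give isopropenyl lactone F9. A second hydroboration of the isopropenyl group with 9-BBN and oxidation with NaBO3 would return to the route at 22.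

3. Step 4. The lithium enolate may add to the ester carbonyl or deprotonate the alkynoate instead of undergoing conjugate addition, the C9=C11 geometry may come out mixed, or sulfonylation may occur at the wrong site of the dienolate. The fallback sets out from 4 and 17 and builds the same diene by cross-coupling. 17 would be protected with dihydropyran to give tetrahydropyranyl ether F10, and hydrozirconation–iodination as in step 12 would give alkenyl iodide F11. Palladium-catalysed α-alkenylation of the enolate of 4 (Pd2(dba)3, a bulky biaryl phosphine, LiHMDS, toluene) would give α-alkenyl ketone F12. KHMDS and PhNTf2 would convert it into dienyl triflate F13. PPTS in methanol would remove the tetrahydropyranyl group and the primary triethylsilyl group together and return to the route at 10.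

**Further compounds**

F1 | step 16 | lactol from 22 (butenolide carbonyl reduced to the hemiacetal) | OC1OC[C@@]2(C)[C@@H](O[Si](CC)(CC)CC)CCC([C@](C(C)CO)(C)CC/C(C)=C/CO[Si](c3ccccc3)(c3ccccc3)C(C)(C)C)=C12
F2 | step 16 | cyclic methyl acetal diol (C3 and C7 hydroxyls free) | COC1OC[C@@]2(C)[C@@H](O)CCC([C@](C(C)CO)(C)CC/C(C)=C/CO[Si](c3ccccc3)(c3ccccc3)C(C)(C)C)=C12
F3 | step 16 | keto aldehyde cyclic methyl acetal | COC1OC[C@@]2(C)C(=O)CCC([C@](C(C)C=O)(C)CC/C(C)=C/CO[Si](c3ccccc3)(c3ccccc3)C(C)(C)C)=C12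
F4 | step 16 | keto aldehyde lactol | OC1OC[C@@]2(C)C(=O)CCC([C@](C(C)C=O)(C)CC/C(C)=C/CO[Si](c3ccccc3)(c3ccccc3)C(C)(C)C)=C12
F5 | step 16 | α-ketol (C6 hydroxyl, C7 ketone) with free C19 hydroxyl | OC[C@@]1(C)C(=O)CCC2=C1C(O)C(=O)C(C)[C@@]2(C)CC/C(C)=C/CO[Si](c3ccccc3)(c3ccccc3)C(C)(C)C
F6 | step 16 | α-ketol C19 acetate | CC(=O)OC[C@@]1(C)C(=O)CCC2=C1C(O)C(=O)C(C)[C@@]2(C)CC/C(C)=C/CO[Si](c3ccccc3)(c3ccccc3)C(C)(C)C
F7 | step 9 | diethyl allylic phosphate of 11 | O=C1OC[C@@]2(C)[C@@H](O[Si](CC)(CC)CC)CCC(/C(C)=C/COP(=O)(OCC)OCC)=C12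
F8 | step 9 | butenolide with C9 bearing methyl, vinyl and isopropenyl | O=C1OC[C@@]2(C)[C@@H](O[Si](CC)(CC)CC)CCC([C@](C(C)=C)(C)C=C)=C12
F9 | step 9 | side-chain coupled isopropenyl butenolide | O=C1OC[C@@]2(C)[C@@H](O[Si](CC)(CC)CC)CCC([C@](C(C)=C)(C)CC/C(C)=C/CO[Si](c3ccccc3)(c3ccccc3)C(C)(C)C)=C12
F10 | step 4 | 2-(but-2-yn-1-yloxy)oxane | CC#CCOC1CCCCO1
F11 | step 4 | 2-{[(2E)-3-iodobut-2-en-1-yl]oxy}oxane | I/C(C)=C/COC1CCCCO1
F12 | step 4 | α-alkenyl ketone from 4 and F11 (C10 epimers) | CC[Si](CC)(CC)OC[C@@]1(C)[C@@H](O[Si](CC)(CC)CC)CCC(/C(C)=C/COC2CCCCO2)C1=O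
F13 | step 4 | dienyl triflate with tetrahydropyranyl ether | CC[Si](CC)(CC)OC[C@@]1(C)[C@@H](O[Si](CC)(CC)CC)CCC(/C(C)=C/COC2CCCCO2)=C1OS(=O)(=O)C(F)(F)F
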